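**The question.** Which flask ends higher in target: Saturday's, with 4.0 mM of second catalyst for 0.50 h, or Tuesday's, with 0.92 mM for 1.5 h?

- which one finishes higher in amount of target, in percent of the solid substrate charged ("neither" within 2 percentage points) (Saturday's / Tuesday's / neither)
- amount of target at the end, in percent of the solid substrate charged, Saturday's
- amount of target at the end, in percent of the solid substrate charged, Tuesday's

| flask | solid substrate | reagent | free catalyst | second catalyst | remark | time |
|---|---|---|---|---|---|---|
| gamma | 0.40 M | 0.52 M | 8 mM (in portions, 2) | 1.3 mM | run made earlier; portions every 1.5 min |  |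
| delta | 0.40 M | 0.52 M | 8 mM (in portions, 2) | 6.2 mM | run made earlier; portions every 1.5 min |  |
| Saturday's | 0.40 M | 0.520 M | 8.0 mM | 4.0 mM | everything together at the start | 0.50 h |
| Tuesday's | 0.40 M | 0.520 M | 8.0 mM (in portions, 2) | 0.92 mM | the portions of free catalyst follow each other after 1.5 min, the first at the start | 1.5 h |

| run | time / min | target / % |
|---|---|---|
| gamma | 6.00 | 0.9 |
| gamma | 20.0 | 10.4 |
| gamma | 30.0 | 18.1 |
| gamma | 50.0 | 33.2 |
| gamma | 60.0 | 40.6 |
| gamma | 90.0 | 57.0 |
| delta | 6.00 | 2.2 |
| delta | 20.0 | 17.2 |
| delta | 30.0 | 27.6 |
| delta | 50.0 | 48.6 |
| delta | 60.0 | 59.0 |
| delta | 90.0 | 73.1 |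

(each reading ± 0.5 percentage points)

- given per volume of solution although it is solid: solid substrate
- steps under discussion: starting material + free catalyst <-> free catalyst + open intermediate; second catalyst + open intermediate <-> catalyst intermediate; reagent + catalyst intermediate -> second catalyst + target; target + free catalyst <-> isomer of the product + free catalyst; solid substrate <-> starting material
- at the start none of the solid substrate is in solution
- what has only dissolved of solid substrate counts as not reacted

**Two slopes.** Between 20.0 min and 60.0 min both earlier runs climb straight, so we read a slope from each, in fractions of the solid substrate charge per minute: gamma gives 0.00755 /min and delta 0.0104 /min. Second catalyst rises by a factor 4.77 between them, the slope by 1.38, so the slope grows less than second catalyst does.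

**Joining them.** A hyperbola through both readings has 0.704 mM as half-saturation value, an apparent Michaelis constant, and a ceiling of 0.0116 /min. Saturday's delivery slope, the fraction of its solid substrate charge turned into target per minute on the straight stretch, is then 0.00990 /min. That lies 0.809 of the way from gamma to delta. Going as far between their readings at 30.0 min gives 25.8 % for Saturday's. Saturday's charges free catalyst at once, but the split in the runs lasts 1.5 min of 30 min, and we neglect it.

**Tuesday's end.** Tuesday's slope comes to 0.00659 /min, and the same join at 90.0 min gives 51.7 %. This link is weak. In the last interval delta has fallen to 0.00470 /min and gamma to 0.00547 /min, so delta has bent harder. We drop delta and scale gamma's last reading by the ratio of slopes, which gives 49.8 %. We commit to Tuesday's, ahead by 24 percentage points.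

**The forecast.** The forecast names Tuesday's, with 25.5 % for Saturday's and 50 % for Tuesday's, and holds that “Adding the catalyst all at once changes little”.

**The result.** Saturday's ends at 26.5 % and Tuesday's at 47.3 %, so Tuesday's finishes higher.

    starting material + free catalyst ⇌ free catalyst + open intermediate (K = 1.30, k = 23.5 /M/min)
    second catalyst + open intermediate ⇌ catalyst intermediate (K = 1300 /M, k = 283 /M/min)
    reagent + catalyst intermediate → second catalyst + target (k = 11.8 /M/min)
    target + free catalyst ⇌ isomer of the product + free catalyst, rate k4*[free catalyst]*[target] forward; the back reaction follows from the equilibrium constant (K = 0.367, k = 8.65 /M/min)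
    solid substrate ⇌ starting material, rate k5*(cs5 - [starting material]) while solid is left; crystals form when [starting material] > cs5 (solubility = 0.170 M, k = 0.0434 /min)

**Heavier charge.** Saturday's 26.5 % equals its delivery slope 0.00990 /min running for 26.7 min of its 30 min. A neighbouring flask is Saturday's with 1.6 M of solid substrate. We keep the flow per volume and those minutes, so its slope falls to a quarter of Saturday's, 0.00247 /min, and its target comes to 6.59 %. That flask gives 6.62 %, with 91 % of its solid substrate still there, solid or dissolved.

The readings stem from a simulated flask for an exercise; scatter was added.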